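Which species holds most of the X charged after 2.0 h in north-east and in west, and how much? X is the limiting reagent, so the reckoning below is a ledger of X units, entry by entry.

| flask | X | Q | remark | time |
|---|---|---|---|---|
| delta | 0.056 M | 3 equiv | run made earlier |  |
| epsilon | 0.042 M | 3 equiv | run made earlier |  |
| north-east | 0.083 M | 3.00 equiv |  | 2.0 h |
| west | 0.083 M | 6.00 equiv |  | 2.0 h |

| run | time / min | D / % | L / % | X / % | G / % |
|---|---|---|---|---|---|
| delta | 10.0 | 5.8 | 1.1 | 50.3 | 27.5 |
| delta | 20.0 | 16.9 | 7.7 | 3.9 | 68.5 |
| delta | 30.0 | 15.5 | 18.9 | 1.0 | 65.7 |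
| delta | 40.0 | 15.7 | 26.3 | 0 | 57.0 |
| delta | 50.0 | 16.6 | 32.8 | 0 | 50.6 |
| delta | 60.0 | 17.9 | 37.4 | 1.0 | 45.4 |
| delta | 80.0 | 17.5 | 49.1 | 0.3 | 34.4 |
| epsilon | 6.00 | 0 | 0 | 78.4 | 1.7 |
| epsilon | 8.00 | 0.9 | 0 | 76.7 | 2.9 |
| epsilon | 12.0 | 3.8 | 0 | 71.2 | 9.7 |
| epsilon | 20.0 | 8.5 | 3.9 | 39.0 | 35.1 |
| epsilon | 30.0 | 18.2 | 8.2 | 9.7 | 59.3 |
| epsilon | 50.0 | 22.2 | 24.4 | 0.2 | 53.5 |
| epsilon | 80.0 | 21.4 | 41.6 | 0 | 36.7 |

(standard deviation of a reading: 1 percentage point)

- percent here means X units held: one D counts as two
- a reading of X is of its free form alone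

- which of these there is most of at the end, counted by the X in it, north-east (X / D / G / L)
- which of these there is most of at the end, counted by the X in it, west (X / D / G / L)
- amount of the one of these that there is most of at the end, in percent of the X charged, north-east
- amount of the one of these that there is most of at the end, in percent of the X charged, west

The first entry closes by itself. At the first reading of epsilon, 19.9 % of the X is missing from the four columns, yet the last reading of epsilon sums to 99.7 %. An unseen form therefore holds X for a while and gives it back, and this reckoning enters zero for it at the end.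

The second entry is D. The ratio of D to G plus L at the last reading, multiplied by the charged c_Q, is 0.0352 M in delta and 0.0344 M in epsilon. Their mean, 0.0348 M, is called here the D toll. Both runs hold the equivalents, so c_Q and c_X moved together, and taking c_Q as the divisor is a commitment. It gives D as 12.3 % in north-east and 6.54 % in west.

The remainder is divided between G and L. In delta, G falls from 65.7 % at 30.0 min to 34.4 % at 80.0 min, a first-order constant of 0.0129 min⁻¹. The clock for this decay starts when X is about half gone, near 10.0 min in delta. Scaling that time by one over c_X times c_Q gives 17.8 min for epsilon, whose X passes half between 12.0 min and 20.0 min. The same scaling gives 4.55 min for north-east and 2.28 min for west. The books close with L at 68.0 % in north-east and 73.1 % in west.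

The forecast gives L at 68 % for north-east and L at 71 % for west, holding that “D is about 6% if Q controls it, otherwise 12%”, so this reckoning stands above it in west. The flask gives L at 68.3 % in north-east and L at 73.9 % in west.

    X + Q + G → 2 G (k = 77.0 M⁻² min⁻¹)
    X + G → D (k = 1.00 M⁻¹ min⁻¹)
    X + Q → G (k = 0.00840 M⁻¹ min⁻¹)
    G → L (k = 0.0130 min⁻¹)
    X ⇌ Z (K = 0.250, k = 0.110 min⁻¹)

D ends at 11.7 % in north-east and 5.49 % in west, against 12.3 % and 6.54 % from the toll, while the step from X to Z makes no difference to L at the end of north-east. A neighbouring flask repeats north-east at 0.033 M of X. The toll of 0.0348 M gives it D of 26.0 % and, with its clock at 28.8 min, L of 51.3 %. That neighbouring flask ends with D at 26.2 % and L at 49.0 %.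

The data stem from a simulated flask for substances that don't exist, noise included.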